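**Retrosynthetic overview**
- The side chain is cut between C4' and C5' by a late alkyl–alkyl Suzuki coupling: a C11 (4R,6R)-6-butenyl lactone plus the C14 arm (E)-8-bromo-1-phenyloct-2-ene.
- The C14 arm comes from benzyl bromide and an (E)-alkenyl boronate made by syn-hydroboration of 7-bromohept-1-yne (from hept-6-yn-1-ol).
- The lactone, the only ring, is closed just before the coupling by oxidative lactonisation of a 1,3,5-triol.
- The C4 carbinol comes from Sharpless epoxidation and Red-Al opening of a (Z)-trisubstituted allylic alcohol, itself made from an (R)-2,2-disubstituted epoxide and a (Z)-alkenyl metal derived from but-2-yn-1-ol.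
- The C6 carbinol comes from the chiral pool: (S)-2-methylglycidol opened by allylmagnesium bromide, then re-closed to the epoxide.

Assumption: (S)-2-methylglycidol (≥98% ee) and allylmagnesium bromide solution are bought; the 2-methoxypropan-2-yl (MOP) acetal serves as protecting group.

**Route**

Step 1
Reactants: 1 but-2-yn-1-ol
Product: 3 (Z)-3-iodobut-2-en-1-ol, via cyclic alkenylalanate 2 (not isolated)
Conditions: Red-Al (1.6 equiv), THF, 0 °C → rt; EtOAc; then I2, THF, −78 → 0 °C
Reagents that add atoms: iodine (II)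
Why: Alkoxide-directed trans-hydroalumination puts Al on C3 cis to the CH2O group (five-membered alanate), and iodo-dealumination with retention gives only the (Z)-iodide.

Step 2
Reactants: 3 (Z)-3-iodobut-2-en-1-ol
Product: 4 (Z)-3-iodo-1-[(2-methoxypropan-2-yl)oxy]but-2-ene
Conditions: 2-methoxypropene (1.5 equiv), PPTS (1 mol %), CH2Cl2, 0 °C; Et3N quench
Reagents that add atoms: 2-methoxypropene (COC(C)=C)
Why: Acid-catalysed addition of the alcohol to the enol ether (acetalisation) gives a base-stable MOP ether that has no new stereocentre and cannot undergo silyl migration in the later vinyllithium.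

Step 3
Reactants: 5 hept-6-yn-1-ol
Product: 6 7-bromohept-1-yne
Conditions: CBr4 (1.2 equiv), PPh3 (1.25 equiv), CH2Cl2, 0 °C
Reagents that add atoms: carbon tetrabromide (BrC(Br)(Br)Br)
Why: Appel bromination of the primary alcohol is SN2 on an alkoxyphosphonium ion and leaves the terminal alkyne untouched.

Step 4
Reactants: 6 7-bromohept-1-yne
Product: 7 2-[(1E)-7-bromohept-1-en-1-yl]-4,4,5,5-tetramethyl-1,3,2-dioxaborolane
Conditions: HBpin (1.1 equiv), Cp2Zr(H)Cl (5 mol %), Et3N (10 mol %), neat, 60 °C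
Reagents that add atoms: pinacolborane ([H]B1OC(C)(C)C(C)(C)O1)
Why: Zirconium-catalysed anti-Markovnikov syn-hydroboration of the terminal alkyne fixes the (E) geometry, and the alkyl bromide is inert to it.

Step 5
Reactants: 7 2-[(1E)-7-bromohept-1-en-1-yl]-4,4,5,5-tetramethyl-1,3,2-dioxaborolane; 8 benzyl bromide
Product: 9 [(2E)-8-bromooct-2-en-1-yl]benzene
Conditions: Pd(PPh3)4 (3 mol %), K3PO4 (3 equiv), THF/H2O 10:1, 60 °C
Reagents that add atoms: none
Why: Suzuki–Miyaura coupling proceeds with retention of the alkene geometry, and Pd(0)/PPh3 adds to the benzylic C–Br bond but not to the unactivated primary alkyl bromide.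

Step 6
Reactants: 10 (S)-2-methylglycidol; 11 allylmagnesium bromide
Product: 12 (2R)-2-methylhex-5-ene-1,2-diol
Conditions: 11 (2.5 equiv), CuI (5 mol %), THF, −30 → 0 °C; aq NH4Cl
Reagents that add atoms: none
Why: Copper-catalysed SN2 opening occurs at the epoxide CH2, so the quaternary C–O bond and its configuration are untouched; the Payne rearrangement of this alkoxide is degenerate and cannot erode ee.

Step 7
Reactants: 12 (2R)-2-methylhex-5-ene-1,2-diol
Product: 14 (2R)-2-(but-3-en-1-yl)-2-methyloxirane, via hydroxy tosylate 13 (not isolated)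
Conditions: TsCl (1.05 equiv), Et3N, Bu2SnO (2 mol %), CH2Cl2, 0 °C → rt; then K2CO3, MeOH, rt; pentane extraction, careful distillation (volatile)
Reagents that add atoms: none
Why: Tin-catalysed sulfonylation is selective for the primary OH, and the tertiary alkoxide then closes by intramolecular Williamson displacement at CH2, so the stereocentre is carried over unchanged.

Step 8
Reactants: 14 (2R)-2-(but-3-en-1-yl)-2-methyloxirane; 4 (Z)-3-iodo-1-[(2-methoxypropan-2-yl)oxy]but-2-ene
Product: 17 (2Z,5R)-1-[(2-methoxypropan-2-yl)oxy]-3,5-dimethylnona-2,8-dien-5-ol, via alkenyllithium 15 (not isolated), via alkenylmagnesium bromide 16 (not isolated)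
Conditions: 4 (1.3 equiv), t-BuLi (2.6 equiv), Et2O, −78 °C; MgBr2·OEt2 (1.4 equiv), −78 → −30 °C; CuI (10 mol %), then 14, THF, −30 → 0 °C; aq NH4Cl
Reagents that add atoms: none
Why: Iodine–lithium exchange and transmetalation retain the (Z) geometry, and the copper-catalysed SN2 epoxide opening occurs at the unhindered CH2, leaving the tertiary carbinol centre intact.

Step 9
Reactants: 17 (2Z,5R)-1-[(2-methoxypropan-2-yl)oxy]-3,5-dimethylnona-2,8-dien-5-ol
Product: 18 (2Z,5R)-3,5-dimethylnona-2,8-diene-1,5-diol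
Conditions: PPTS (5 mol %), MeOH, 0 °C → rt
Reagents that add atoms: none
Why: Transacetalisation to methanol removes the very labile MOP group under conditions too mild to ionise the allylic or tertiary alcohol.

Step 10
Reactants: 18 (2Z,5R)-3,5-dimethylnona-2,8-diene-1,5-diol
Product: 19 [(2S,3R)-3-[(2R)-2-hydroxy-2-methylhex-5-en-1-yl]-3-methyloxiran-2-yl]methanol
Conditions: Ti(OiPr)4 (1.0 equiv), L-(+)-DET (1.2 equiv), TBHP (2 equiv, decane), 4 Å MS, CH2Cl2, −25 °C
Reagents that add atoms: tert-butyl hydroperoxide (CC(C)(C)OO)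
Why: Sharpless asymmetric epoxidation under reagent control: with a (Z)-3,3-disubstituted (nerol-type) allylic alcohol, L-(+)-tartrate gives the (2S,3R)-epoxide, which sets the future C4 carbinol (dr about 15:1 expected, minor isomer removed by chromatography).

Step 11
Reactants: 19 [(2S,3R)-3-[(2R)-2-hydroxy-2-methylhex-5-en-1-yl]-3-methyloxiran-2-yl]methanol
Product: 20 (3S,5R)-3,5-dimethylnon-8-ene-1,3,5-triol
Conditions: Red-Al (3 equiv), THF, 0 °C → rt; Rochelle salt
Reagents that add atoms: none
Why: Alkoxide-directed intramolecular hydride delivery opens the 2,3-epoxy alcohol at C2 to the 1,3-diol; the C–O bond at the quaternary carbon is not broken, so its configuration is retained.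

Step 12
Reactants: 20 (3S,5R)-3,5-dimethylnon-8-ene-1,3,5-triol
Product: 23 (4R,6R)-6-(but-3-en-1-yl)-4-hydroxy-4,6-dimethyloxan-2-one, via hydroxy aldehyde 21 (not isolated), via lactol 22 (not isolated)
Conditions: TEMPO (0.2 equiv), PhI(OAc)2 (3 equiv), CH2Cl2, rt
Reagents that add atoms: none
Why: Oxoammonium (TEMPO/BAIB) oxidation touches only the primary alcohol; the aldehyde is trapped by the δ-tertiary OH as a six-membered lactol, which is oxidised on to the lactone while both tertiary carbinols stay unchanged.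

Step 13
Reactants: 23 (4R,6R)-6-(but-3-en-1-yl)-4-hydroxy-4,6-dimethyloxan-2-one; 9 [(2E)-8-bromooct-2-en-1-yl]benzene
Product: 25 Trisphaerolide A, via B-alkyl-9-BBN 24 (not isolated)
Conditions: 9-BBN (1.3 equiv), THF, 0 °C → rt; then K3PO4·H2O (3 equiv), stir; then 9 (1.0 equiv), Pd(OAc)2 (4 mol %), PCy3 (8 mol %), THF, rt
Reagents that add atoms: none
Why: Anti-Markovnikov hydroboration of the only terminal alkene followed by a Fu-type alkyl–alkyl Suzuki–Miyaura coupling (PCy3 suppresses β-hydride elimination) joins the two halves; no stereocentre or alkene geometry is touched, and B–H is quenched by the wet base before the (E)-alkene of 9 is added.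

**Compound list**
1 | but-2-yn-1-ol | CC#CCO | starting material
2 | sodium 2,2-bis(2-methoxyethoxy)-3-methyl-2,5-dihydro-1,2-oxaluminol-2-uide (cyclic alkenylalanate) | [Na+].CC1=CCO[Al-]1(OCCOC)OCCOC | intermediate
3 | (Z)-3-iodobut-2-en-1-ol | C/C(I)=C/CO | intermediate
4 | (Z)-3-iodo-1-[(2-methoxypropan-2-yl)oxy]but-2-ene | C/C(I)=C/COC(C)(C)OC | intermediate
5 | hept-6-yn-1-ol | C#CCCCCCO | starting material
6 | 7-bromohept-1-yne | C#CCCCCCBr | intermediate
7 | 2-[(1E)-7-bromohept-1-en-1-yl]-4,4,5,5-tetramethyl-1,3,2-dioxaborolane | BrCCCCC/C=C/B1OC(C)(C)C(C)(C)O1 | intermediate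
8 | benzyl bromide | BrCc1ccccc1 | starting material
9 | [(2E)-8-bromooct-2-en-1-yl]benzene | BrCCCCC/C=C/Cc1ccccc1 | intermediate
10 | (S)-2-methylglycidol, [(2S)-2-methyloxiran-2-yl]methanol | C[C@]1(CO)CO1 | starting material
11 | allylmagnesium bromide | C=CC[Mg]Br | starting material
12 | (2R)-2-methylhex-5-ene-1,2-diol | C[C@](O)(CO)CCC=C | intermediate
13 | (2R)-2-hydroxy-2-methylhex-5-en-1-yl 4-methylbenzenesulfonate | C[C@](O)(COS(=O)(=O)c1ccc(C)cc1)CCC=C | intermediate
14 | (2R)-2-(but-3-en-1-yl)-2-methyloxirane | C[C@]1(CO1)CCC=C | intermediate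
15 | [(2E)-4-[(2-methoxypropan-2-yl)oxy]but-2-en-2-yl]lithium | C/C([Li])=C/COC(C)(C)OC | intermediate
16 | [(2Z)-4-[(2-methoxypropan-2-yl)oxy]but-2-en-2-yl]magnesium bromide | C/C([Mg]Br)=C/COC(C)(C)OC | intermediate
17 | (2Z,5R)-1-[(2-methoxypropan-2-yl)oxy]-3,5-dimethylnona-2,8-dien-5-ol | C[C@](O)(C/C(C)=C\COC(C)(C)OC)CCC=C | intermediate
18 | (2Z,5R)-3,5-dimethylnona-2,8-diene-1,5-diol | C[C@](O)(C/C(C)=C\CO)CCC=C | intermediate
19 | [(2S,3R)-3-[(2R)-2-hydroxy-2-methylhex-5-en-1-yl]-3-methyloxiran-2-yl]methanol | C[C@](O)(C[C@@]1(C)O[C@H]1CO)CCC=C | intermediate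
20 | (3S,5R)-3,5-dimethylnon-8-ene-1,3,5-triol | C[C@](O)(C[C@@](C)(O)CCO)CCC=C | intermediate
21 | (3R,5R)-3,5-dihydroxy-3,5-dimethylnon-8-enal | C[C@](O)(C[C@@](C)(O)CC=O)CCC=C | intermediate
22 | (2RS,4R,6R)-6-(but-3-en-1-yl)-4,6-dimethyloxane-2,4-diol (lactol, anomeric mixture) | C[C@]1(O)CC(O)O[C@](C)(CCC=C)C1 | intermediate
23 | (4R,6R)-6-(but-3-en-1-yl)-4-hydroxy-4,6-dimethyloxan-2-one | C[C@]1(O)CC(=O)O[C@](C)(CCC=C)C1 | intermediate
24 | (4R,6R)-6-[4-(9-borabicyclo[3.3.1]nonan-9-yl)butyl]-4-hydroxy-4,6-dimethyloxan-2-one | C[C@]1(O)CC(=O)O[C@](C)(CCCCB2C3CCCC2CCC3)C1 | intermediate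
25 | Trisphaerolide A, (4R,6R)-4-hydroxy-4,6-dimethyl-6-[(10E)-12-phenyldodec-10-en-1-yl]oxan-2-one | C[C@]1(O)CC(=O)O[C@](C)(CCCCCCCCC/C=C/Cc2ccccc2)C1 | target

**Totals**
Total step count: 13. Longest linear sequence: 8 steps (steps 6–13, from (S)-2-methylglycidol); the side branches are steps 1–2 and steps 3–5.

**Steps most likely to fail, with fallbacks**

Step 8 (alkenyl–copper opening of a 2,2-disubstituted epoxide). The epoxide may instead give bromohydrin or rearrange under the Lewis-acidic magnesium salts. The fallback sets out from 14 and comes back at 20. Open 14 with lithium acetylide–ethylenediamine (DMSO, rt) to (4R)-4-methyloct-7-en-1-yn-4-ol F1. Negishi zirconium-catalysed carboalumination (Me3Al, cat. Cp2ZrCl2, CH2Cl2) gives dimethyl[(1E,4R)-4-(dimethylalumanyloxy)-2,4-dimethylocta-1,7-dien-1-yl]alumane F2, which is turned into the ate complex with n-BuLi and trapped with paraformaldehyde to give (2E,5R)-3,5-dimethylnona-2,8-diene-1,5-diol F3. Because the alkene geometry is now (E), Sharpless epoxidation is run with D-(−)-DET and gives [(2R,3R)-3-[(2R)-2-hydroxy-2-methylhex-5-en-1-yl]-3-methyloxiran-2-yl]methanol F4, with the same configuration at the quaternary epoxide carbon. Red-Al opening as in step 11 then gives triol 20.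

Step 12 (oxidative lactonisation onto a tertiary hydroxyl). Lactol formation with the hindered tertiary OH may be slow, leading to over-oxidation or retro-aldol loss. The fallback sets out from 20 and comes back at 23, closing the ring by acylation instead of lactol oxidation. Oxidise 20 only to aldehyde 21 (SO3·pyridine, DMSO, iPr2NEt), then Pinnick oxidation (NaClO2, NaH2PO4, 2-methylbut-2-ene) gives (3R,5R)-3,5-dihydroxy-3,5-dimethylnon-8-enoic acid F5. Activation as the mixed anhydride (2,4,6-trichlorobenzoyl chloride, Et3N, then DMAP, toluene) closes the six-membered ring to 23.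

Step 13 (alkyl–alkyl Suzuki coupling as the last step). Risks are slow oxidative addition, Pd–H isomerisation of the allylbenzene alkene towards the styrene, and partial lactone opening by the wet base (reversed by acidic work-up). The fallback sets out from 23 and comes back at 25, with the polarity of the two halves reversed. Hydroborate 23 with 9-BBN and oxidise with NaBO3·4H2O to (4R,6R)-4-hydroxy-6-(4-hydroxybutyl)-4,6-dimethyloxan-2-one F6, then I2, PPh3 and imidazole give (4R,6R)-4-hydroxy-6-(4-iodobutyl)-4,6-dimethyloxan-2-one F7. Bromide 9 is converted with activated Zn dust and LiCl (THF, 50 °C) into [(6E)-8-phenyloct-6-en-1-yl]zinc bromide F8. A nickel-catalysed alkyl–alkyl Negishi coupling of F7 with F8 (2.5 equiv; Ni(acac)2, 4-fluorostyrene, THF/NMP, −20 °C → rt) then gives 25.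

**Further compounds**
F1 | step 8 | (4R)-4-methyloct-7-en-1-yn-4-ol | C[C@](O)(CC#C)CCC=C
F2 | step 8 | dimethyl[(1E,4R)-4-(dimethylalumanyloxy)-2,4-dimethylocta-1,7-dien-1-yl]alumane | C[C@](O[Al](C)C)(C/C(C)=C/[Al](C)C)CCC=C
F3 | step 8 | (2E,5R)-3,5-dimethylnona-2,8-diene-1,5-diol | C[C@](O)(C/C(C)=C/CO)CCC=C
F4 | step 8 | [(2R,3R)-3-[(2R)-2-hydroxy-2-methylhex-5-en-1-yl]-3-methyloxiran-2-yl]methanol | C[C@](O)(C[C@@]1(C)O[C@@H]1CO)CCC=C
F5 | step 12 | (3R,5R)-3,5-dihydroxy-3,5-dimethylnon-8-enoic acid | C[C@](O)(C[C@@](C)(O)CC(=O)O)CCC=C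
F6 | step 13 | (4R,6R)-4-hydroxy-6-(4-hydroxybutyl)-4,6-dimethyloxan-2-one | C[C@]1(O)CC(=O)O[C@](C)(CCCCO)C1
F7 | step 13 | (4R,6R)-4-hydroxy-6-(4-iodobutyl)-4,6-dimethyloxan-2-one | C[C@]1(O)CC(=O)O[C@](C)(CCCCI)C1
F8 | step 13 | [(6E)-8-phenyloct-6-en-1-yl]zinc bromide | Br[Zn]CCCCC/C=C/Cc1ccccc1
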